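The earlier runs and the new flask come from a simulation for an exercise, noise included.

South-west and west were the two flasks I had to judge: the same Z and J, different D, each stopped at 6.0 min.

| setting | Thursday's | Wednesday's | Tuesday's | south-west | west |
|---|---|---|---|---|---|
| D | 0.025 M | 0.053 M | 0.099 M | 0.10 M | 0.030 M |
| J | 1 mM | 1 mM | 1 mM | 1.00 mM | 1.00 mM |
| Z | 3.6 mM | 3.6 mM | 3.6 mM | 3.6 mM | 3.6 mM |
| remark | run made earlier | run made earlier | run made earlier |  |  |
| time |  |  |  | 6.0 min | 6.0 min |

- which of the two ends with the longer chains by the average number of monomer units in a chain (chains begun, living or dead) ("neither" if they lie within 10%) (south-west / west / neither)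
- average number of monomer units in a chain (chains begun, living or dead) at the end, south-west
- average number of monomer units in a chain (chains begun, living or dead) at the end, west

- the average divides the monomer in chains by the number of chains begun, living and dead together
- the earlier runs do not show the number of chains; that part of a forecast is a guess

| run | time / min | E / % | D / % |
|---|---|---|---|
| Thursday's | 0.500 | 1.7 | 98.7 |
| Thursday's | 1.00 | 3.5 | 96.6 |
| Thursday's | 2.50 | 10.6 | 90.2 |
| Thursday's | 6.00 | 24.1 | 74.7 |
| Wednesday's | 1.50 | 6.5 | 93.2 |
| Wednesday's | 3.00 | 14.8 | 86.4 |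
| Wednesday's | 5.00 | 22.7 | 77.8 |
| Wednesday's | 6.00 | 25.7 | 73.6 |
| Tuesday's | 0.833 | 3.5 | 96.0 |
| Tuesday's | 2.00 | 10.6 | 88.3 |
| Tuesday's | 4.00 | 20.8 | 79.9 |
| Tuesday's | 6.00 | 25.3 | 74.4 |

(each reading ± 0.5 percentage points)

I read the last row of each run against the others. At 6.00 min, E stood at 24.1% of the D charged on Thursday, 25.7% on Wednesday and 25.3% on Tuesday. The charge of D rose by a factor of 3.96 from Thursday to Tuesday, yet the share spread over 1.6 percentage points against a scatter of 0.5 points, and not in the order of the charges. That is how a pseudo-first-order loss of D looks, so I froze the share at the mean, 25.0%.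

The earlier runs do not show the number of chains, so I guessed that each Z charged begins one. That gives the charge length: frozen share times D charged, divided by Z charged. At the same E, with one chain for each Z used, any Z left unused raises the length above it. South-west came to 6.95 and west to 2.09, so I expected south-west longer by a factor of 3.33.

The forecast named south-west, with 8.3 and 2.5, both above my figures, on the ground that “Chains begun should be set by Z and J, not D”.

South-west ended longer, at 7.31 units against 2.86 in west.

    D + Z → Q + E (k = 0.140 M⁻¹ s⁻¹)
    2 Q → G (k = 1.30 M⁻¹ s⁻¹)
    Q + J → X (k = 0.320 M⁻¹ s⁻¹)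
    D + Q → E + Q, rate k4*[Q]*[D] (k = 0.480 M⁻¹ s⁻¹)

Each Z used begins one chain in these equations. At 6.00 min, south-west had 1.4% of its Z left, and its charge length of 6.95 stood against a result of 7.31. West had 27% left, and its charge length divided by the part of Z used gives 2.85.

A neighbour of south-west, charged with 0.17 M of D, has a charge length of 11.8. It gave 12.0, with E at 25.3% and 0.070% of its Z left.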